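**Assumption:** The target is drawn as the enol of each triketone, and CIP labels are taken from the given SMILES, which gives (R,R). Compound 9 has the same spatial arrangement as the target but is labelled (S,S) because the CIP priority order at the benzylic carbon changes. The chiral ligand enantiomer named in Step 4 is assumed to give this series; the other enantiomer would be used if the opposite one formed.

## Retrosynthetic overview
- Myrtucommulone F (10) is formed from bis-adduct 9 by a double Dieckmann-type cyclisation. Both tetramethyl-cyclohexanetrione rings close at once, through C3–C4 bond formation.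
- Bis-adduct 9 comes from hexanoylphloroglucinol (3) and two equivalents of an alkylidene diketoester (8). A catalytic enantioselective double Friedel–Crafts alkylation sets both benzylic (CH–iPr) stereocentres.
- Alkylidene 8 comes from isobutyraldehyde (7) and the acyclic diketoester 6. Compound 6 comes from 3-methylbutan-2-one (4) and a dimethylmalonyl half-ester chloride (5).
- Ring order: the central arene is present from the start. Both trione rings form last, in one operation.

## Route

**Step 1**
Reactants: 1 phloroglucinol; 2 hexanoyl chloride
Product: 3 1-(2,4,6-trihydroxyphenyl)hexan-1-one (hexanoylphloroglucinol)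
Conditions: AlCl3, PhNO2/CH2Cl2, 0 °C → rt
Reagents that add atoms: hexanoyl chloride, CCCCCC(=O)Cl (reactant 2)
Why: Friedel–Crafts C-acylation of the very electron-rich triol stops at the mono-acyl stage, because the chelated acyl group deactivates the ring.

**Step 2**
Reactants: 4 3-methylbutan-2-one (2.2 equiv); 5 methyl 3-chloro-2,2-dimethyl-3-oxopropanoate (1 equiv)
Product: 6 methyl 2,2,6-trimethyl-3,5-dioxoheptanoate
Conditions: LDA (2.2 equiv), THF, –78 → 0 °C; then aq. NH4Cl
Reagents that add atoms: acid chloride 5, COC(=O)C(C)(C)C(=O)Cl (reactant 5)
Why: Acylation of the kinetic lithium enolate, which forms at the methyl group, gives the 1,3-diketone. The second equivalent of enolate deprotonates the product and so prevents over-acylation.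

**Step 3**
Reactants: 6; 7 isobutyraldehyde
Product: 8 methyl 2,2,6-trimethyl-4-(2-methylpropanoyl)-3-oxohept-4-enoate (alkylidene 1,3-diketone, E/Z mixture)
Conditions: TiCl4, pyridine, THF/CH2Cl2, 0 °C → rt, 3 h. The crude product is used immediately.
Reagents that add atoms: isobutyraldehyde, CC(C)C=O (reactant 7)
Why: Lehnert-type Knoevenagel condensation gives the bidentate Michael acceptor without any amine base, so no racemic background reaction occurs in Step 4.

**Step 4**
Reactants: 3 (1 equiv); 8 (2.4 equiv)
Product: 9 bis-adduct, (S,S) at both benzylic carbons (the same spatial arrangement as the target's R,R)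
Conditions: Cu(OTf)2 (20 mol %), (S,S)-tBu-BOX (22 mol %), 4 Å MS, CH2Cl2, –20 °C → rt, 72 h
Reagents that add atoms: none beyond the numbered reactants
Why: Catalytic enantioselective Friedel–Crafts (Michael-type) alkylation. The chiral Cu(II) chelates the diketone and blocks one enantioface, so the nucleophilic C3 and C5 of 3 attack the β-carbon to set each CH(iPr)Ar centre; catalyst control on the second addition enriches the C2-symmetric (S,S) isomer over the (S,R) isomer (Horeau-type amplification).
Proposed new method: the closest known reaction is Cu–BOX-catalysed Friedel–Crafts addition of electron-rich arenes to alkylidene β-dicarbonyls. The extension is to a hexanoylphloroglucinol as the arene, to two sequential additions, and to a β-branched aliphatic alkylidene diketone.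

**Step 5**
Reactants: 9
Product: 10 Myrtucommulone F
Conditions: (i) NaH (5.2 equiv), THF, 0 °C, 30 min; (ii) LDA (2.4 equiv), –78 → 0 °C, then 45 °C, 6 h; (iii) 1 M HCl to pH 2, 0 °C
Reagents that add atoms: none
Why: NaH removes the five acidic protons (three ArOH and two diketone C–H). LDA then forms the γ-dianion of each diketone at the isopropyl CH. This is the only possible site, because the CMe2 on the other side has no α-H. Each dianion closes by an intramolecular Claisen–Dieckmann attack on the methyl ester, giving both 2,2,4,4-tetramethylcyclohexane-1,3,5-trione rings and two equivalents of MeOH at once, with the stable trione enolates as the driving force. The benzylic centres are non-acidic and sit inside a polyanion, which suppresses retro-Michael scission, so they are not touched.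
Proposed new method: the closest known reaction is Weiler γ-dianion alkylation/acylation and the Dieckmann synthesis of cyclohexane-1,3-diones from 5-oxo esters. The extension is a double closure onto a hindered pivalate-type ester to make two adjacent quaternary carbons in a polyphenoxide.

## Compound list
1 | phloroglucinol | Oc1cc(O)cc(O)c1 | starting material
2 | hexanoyl chloride | CCCCCC(=O)Cl | starting material
3 | 1-(2,4,6-trihydroxyphenyl)hexan-1-one | CCCCCC(=O)c1c(O)cc(O)cc1O | intermediate
4 | 3-methylbutan-2-one | CC(=O)C(C)C | starting material
5 | methyl 3-chloro-2,2-dimethyl-3-oxopropanoate | COC(=O)C(C)(C)C(=O)Cl | starting material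
6 | methyl 2,2,6-trimethyl-3,5-dioxoheptanoate | COC(=O)C(C)(C)C(=O)CC(=O)C(C)C | intermediate
7 | isobutyraldehyde | CC(C)C=O | starting material
8 | methyl 2,2,6-trimethyl-4-(2-methylpropanoyl)-3-oxohept-4-enoate | COC(=O)C(C)(C)C(=O)C(=CC(C)C)C(=O)C(C)C | intermediate
9 | bis-adduct, (S,S) by CIP | CCCCCC(=O)c1c(O)c([C@H](C(C(=O)C(C)C)C(=O)C(C)(C)C(=O)OC)C(C)C)c(O)c([C@H](C(C(=O)C(C)C)C(=O)C(C)(C)C(=O)OC)C(C)C)c1O | intermediate
10 | Myrtucommulone F (R,R) | CCCCCC(=O)c1c(O)c([C@H](C2=C(O)C(C)(C)C(=O)C(C)(C)C2=O)C(C)C)c(O)c([C@H](C2=C(O)C(C)(C)C(=O)C(C)(C)C2=O)C(C)C)c1O | target

## Totals
Total steps: 5. Longest linear sequence: 4 (4 → 6 → 8 → 9 → 10).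

## Three steps most likely to fail
1. **Step 5 (double γ-dianion Dieckmann).**
   - Risks: incomplete dianion formation in the polyphenoxide, retro-Claisen ring opening of the trione, or retro-Michael racemisation on work-up.
   - Fallback: drop the ring-forming closure. Make syncarpic acid by exhaustive methylation of phloroglucinol (MeI, NaOMe), then add it to the o-quinone methide generated from 3 and 7 under chiral phosphoric acid catalysis.
2. **Step 4 (enantioselective double Friedel–Crafts).**
   - Risks: Cu poisoning by the chelating acylphloroglucinol, low ee or poor (S,S)/(S,R) ratio with the β-branched substrate, or cyclisation of the adduct to a 4H-chromene.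
   - Fallback: change the activation mode. Run a chiral phosphoric acid (TRIP-type) H-bond-catalysed three-component reaction of 3, 7 and 6 through the o-quinone methide, at low temperature and without a metal.
3. **Step 2 (C- versus O-acylation of the lithium enolate by the hindered acid chloride).**
   - Risk: the enol ester forms instead of the diketone.
   - Fallback: build 6 by aldol addition of the lithium enolate of 4 to methyl 2,2-dimethyl-3-oxopropanoate, followed by Dess–Martin oxidation of the β-hydroxy ketone.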